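The earlier runs and the new flask are calculated with made-up constants; the scatter is artificial.

Take the target first, for it is what the five flasks are asked about, and they differ in temperature and nothing else.

| flask | substrate | catalyst | temperature | remark | time |
|---|---|---|---|---|---|
| east | 1.5 M | 3.8 mM | −5 °C | run made earlier |  |
| west | 1.5 M | 15 mM | 28 °C | run made earlier |  |
| south-west | 3 M | 7.5 mM | −5 °C | run made earlier |  |
| Tuesday's | 1.5 M | 7.5 mM | 20 °C |  | 25 h |
| Friday's | 1.5 M | 7.5 mM | 40 °C |  | 25 h |
| Sunday's | 1.5 M | 7.5 mM | −20 °C |  | 25 h |
| Wednesday's | 1.5 M | 7.5 mM | 0 °C |  | 25 h |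
| Saturday's | 1.5 M | 7.5 mM | −10 °C |  | 25 h |

| run | time / h | target / % |
|---|---|---|
| east | 6.00 | 3 |
| east | 15.0 | 10 |
| east | 30.0 | 12 |
| east | 96.0 | 19 |
| west | 6.00 | 76 |
| west | 12.0 | 78 |
| west | 20.0 | 76 |
| west | 25.0 | 79 |
| south-west | 6.00 | 6 |
| south-west | 15.0 | 7 |
| south-west | 30.0 | 9 |
| south-west | 96.0 | 16 |

(each reading ± 2 percentage points)

- the flasks by amount of target, in percent of the substrate charged, highest first, at 25 h (Tuesday's / Friday's / Sunday's / Wednesday's / Saturday's)
- the amount of target, in percent of the substrate charged of the flask you put first, at 25 h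
- the amount of target, in percent of the substrate charged of the flask you put last, at 25 h



In the west run the target stands flat from the first reading on, so freeze it: call the mean of the four readings the ceiling, 77.2 % of the charge. Now try the bench rule that a rate doubles every 10.0 K. Between east and west it promises a factor of 9.85.

Read the slopes instead, as fractions of the charge per hour. East gives 0.00400 h⁻¹ on average up to 30.0 h, and west at least 0.127 h⁻¹ up to 6.00 h, since it was already flat there. Their ratio, at least 31.7 as read, is more than the rule allows, and there the rule stops unless catalyst makes up the difference. West has 15 mM against east's 3.8 mM, so catalyst might bridge the gap, but south-west, with 7.5 mM against 3.8 mM, shows 9 % against 12 % at 30.0 h. Its substrate changed too, so this is a choice: take the slope as free of catalyst.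

Then the ratio gives the steepness, the factor by which the slope grows per 10.0 K, 2.85 or more, as read. Scale east's slope by it and let the line bend exponentially into the ceiling. Wednesday's comes to 15.2 %, Saturday's to 5.70 %, Sunday's to 2.05 %, Tuesday's to 64.1 % and Friday's to 77.2 %. Hold these loosely: east's 19 % at 96.0 h lies lower than the curve's 30.3 %.

The forecast reads Tuesday's > Friday's > Wednesday's > Saturday's > Sunday's, with 78 % in the first flask and 4 % in the last, and says that this “top pair is the least certain part of the order”; it puts Tuesday's first, where I put Friday's.

The flasks give Friday's > Tuesday's > Wednesday's > Saturday's > Sunday's, with 79.9 % in Friday's and 1.79 % in Sunday's.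

    substrate ⇌ target (K = 4.40, k = 0.191 h⁻¹, Ea = 83.0 kJ mol⁻¹, ΔH = 0 kJ mol⁻¹)
    substrate + catalyst ⇌ isomer of the product + catalyst, rate k2*[substrate]*[catalyst] forward; the back reaction follows from the equilibrium constant (K = 0.469, k = 70.5 L mol⁻¹ h⁻¹, Ea = 54.0 kJ mol⁻¹, ΔH = −57.0 kJ mol⁻¹)
    (constants at 20 °C)

Wednesday's shows kinetic against thermodynamic control: 61.0 % isomer of the product and 15.6 % target at 25.0 h, then 38.2 % and 47.5 % at 250 h. The steepness had put Sunday's at 2.05 % of target. For a repeat of Friday's at 15 °C it gives 50.2 % of target, and that flask holds 63.4 %.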